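**Plan**

- Retrosynthesis: the aryl–acyl bond C1'–C(=O) is cut first (aryllithium plus cinnamic Weinreb amide). Ring A is then cut at C4'–C5', C6'–C1' and C3'–C4' into a cyclobutenone and methoxyacetylene, and the cyclobutenone into an aldoketene and (triisopropylsilyloxy)acetylene. The chain is cut at C5=C6 (cross-metathesis) and at C7–CH2 (allylic alkylation).
- Enabling feature: ring A is a 1,3,5-trioxygenated benzene in which C3' carries C7 between two oxygens and the C6' methoxyl is para to it. C4'–O maps onto a ketene carbonyl, C2'–O onto the 3-silyloxy group of a cyclobutenone whose C4 is C3', and C6'–OMe onto methoxyacetylene.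
- Forward: an aryl-pentenoic acid and a homoallylic silyl ether are joined by cross-metathesis, the acid is turned into the four-membered ring, ring A is built around it, and the cinnamoyl group is attached last. Once both flanking oxygens carry the same silyl group the two free ring-A carbons are equivalent, so the acylation has no regiochemical issue.
- Stereochemistry: C7 comes from an iridium-catalysed asymmetric allylic alkylation, C3 from a Keck allylation, the C5=C6 (E)-alkene from metathesis and the chalcone (E)-alkene from the amide. Neither stereocentre is touched after it is set.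

Key step: step 15

Abbreviations: TBS = tert-butyldimethylsilyl; TIPS = triisopropylsilyl; TBSO/TIPSO = the silyloxy groups; 4-TIPSO-phenyl = 4-(triisopropylsilyloxy)phenyl; L = O,O'-[(S)-1,1'-binaphthyl-2,2'-diyl] N,N-bis[(S)-1-phenylethyl]phosphoramidite; TBD = 1,5,7-triazabicyclo[4.4.0]dec-5-ene.

Assumption: the facial sense of the [Ir(cod)Cl]2/L catalyst (step 4) and of the (S)-BINOL/Ti(OiPr)4 catalyst (step 9) is taken by analogy with the parent cinnamyl carbonate and 3-phenylpropanal; the mirror-image ligand would be used if a model run showed the opposite sense.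

Remark: C1–C7 and C1'–C6' are the diarylheptanoid and ring-A locants of the target. CIP descriptors are those of each individual compound, so the unchanged C7 centre is R or S depending on its neighbours. Metal alkoxides and chelates that are only protonated on work-up are not numbered.

**Route**

Step 1
Reactants: 1 ethyl (E)-4-hydroxycinnamate
Product: 2 ethyl (E)-3-[4-(TBSO)phenyl]prop-2-enoate
Conditions: TBSCl, imidazole, DMF, rt
Reagents that add atoms: tert-butyldimethylsilyl chloride, CC(C)(C)[Si](C)(C)Cl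
Why: Imidazole-promoted O-silylation of the phenol masks the acidic OH for the hydride and iridium steps; this silyl ether is deliberately temporary and is shed in step 5.

Step 2
Reactants: 2 ethyl (E)-3-[4-(TBSO)phenyl]prop-2-enoate
Product: 3 (E)-3-[4-(TBSO)phenyl]prop-2-en-1-ol
Conditions: i-Bu2AlH (2.2 equiv), CH2Cl2, −78 °C; aq. potassium sodium tartrate
Reagents that add atoms: none
Why: 1,2-Reduction of the conjugated ester by i-Bu2AlH at low temperature should give the (E)-allylic alcohol without conjugate reduction or loss of the aryl silyl ether.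

Step 3
Reactants: 3 (E)-3-[4-(TBSO)phenyl]prop-2-en-1-ol
Product: 4 (E)-3-[4-(TBSO)phenyl]prop-2-en-1-yl methyl carbonate
Conditions: ClCO2Me, pyridine, CH2Cl2, 0 °C
Reagents that add atoms: methyl chloroformate, COC(=O)Cl
Why: Pyridine-mediated acylation of the primary allylic alcohol gives the allylic carbonate, the usual leaving group for iridium-catalysed allylic substitution.

Step 4
Reactants: 4 (E)-3-[4-(TBSO)phenyl]prop-2-en-1-yl methyl carbonate; 5 dimethyl malonate
Product: 6 dimethyl 2-{(1R)-1-[4-(TBSO)phenyl]prop-2-en-1-yl}propanedioate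
Conditions: [Ir(cod)Cl]2 (2 mol %), L (4 mol %), TBD (8 mol %), THF, rt
Reagents that add atoms: none
Why: Iridium-catalysed branched-selective asymmetric allylic alkylation: the catalyst formed from [Ir(cod)Cl]2 and L ionises the carbonate, and the malonate (deprotonated by the released methoxide) attacks the aryl-substituted allyl terminus on the face left open by the (Sa,S,S)-ligand, which sets the future C7 as (R) in 6.

Step 5
Reactants: 6 dimethyl 2-{(1R)-1-[4-(TBSO)phenyl]prop-2-en-1-yl}propanedioate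
Product: 8 (3S)-3-(4-hydroxyphenyl)pent-4-enoic acid, via malonic acid 7 (not isolated)
Conditions: LiOH, THF/MeOH/H2O, 40 °C; aq. HCl to pH 2; then pyridine, 100 °C
Reagents that add atoms: lithium hydroxide, [Li+].[OH-]
Why: Saponification of both esters (which also cleaves the labile aryl TBS ether) followed by thermal decarboxylation of the malonic acid through its cyclic transition state should give the monoacid, and C7 is not acidic under these conditions (its descriptor becomes S only because the CIP ranking changes).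

Step 6
Reactants: 8 (3S)-3-(4-hydroxyphenyl)pent-4-enoic acid
Product: 10 (3S)-3-(4-TIPSO-phenyl)pent-4-enoic acid, via silyl ester 9 (not isolated)
Conditions: TIPSCl (2.5 equiv), imidazole, DMF, rt; then K2CO3, MeOH/THF/H2O, rt; aq. HCl to pH 4
Reagents that add atoms: triisopropylsilyl chloride, CC(C)[Si](Cl)(C(C)C)C(C)C
Why: Silyl chloride/imidazole silylation caps both the phenol and the acid, and the far more labile silyl ester is then solvolysed selectively by carbonate in methanol, leaving the robust aryl TIPS ether.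

Step 7
Reactants: 11 methyl 3-(4-hydroxyphenyl)propanoate
Product: 12 methyl 3-(4-TIPSO-phenyl)propanoate
Conditions: TIPSCl, imidazole, DMF, rt
Reagents that add atoms: triisopropylsilyl chloride, CC(C)[Si](Cl)(C(C)C)C(C)C
Why: Imidazole-promoted silylation gives an aryl TIPS ether that tolerates the hydride, Lewis-acid, metathesis and organolithium conditions used later.

Step 8
Reactants: 12 methyl 3-(4-TIPSO-phenyl)propanoate
Product: 13 3-(4-TIPSO-phenyl)propanal
Conditions: i-Bu2AlH (1.05 equiv), CH2Cl2, −78 °C; MeOH, aq. potassium sodium tartrate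
Reagents that add atoms: none
Why: Partial reduction of the ester with one equivalent of i-Bu2AlH at −78 °C should stop at the aldehyde because the tetrahedral O–Al(i-Bu)2 hemiacetal collapses only on work-up.

Step 9
Reactants: 13 3-(4-TIPSO-phenyl)propanal
Product: 14 (3R)-1-(4-TIPSO-phenyl)hex-5-en-3-ol
Conditions: allylSnBu3, (S)-BINOL (10 mol %), Ti(OiPr)4 (10 mol %), 4 Å MS, CH2Cl2, −20 °C; aq. NaHCO3
Reagents that add atoms: allyltributyltin, C=CC[Sn](CCCC)(CCCC)CCCC
Why: Keck asymmetric allylation: the (S)-BINOL/Ti(OiPr)4 Lewis acid activates the aldehyde and shields one face so that the allylstannane adds to the si face, setting C3 as (R).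

Step 10
Reactants: 14 (3R)-1-(4-TIPSO-phenyl)hex-5-en-3-ol
Product: 15 (3R)-3-(TBSO)-1-(4-TIPSO-phenyl)hex-5-ene
Conditions: TBSCl, imidazole, DMF, rt
Reagents that add atoms: tert-butyldimethylsilyl chloride, CC(C)(C)[Si](C)(C)Cl
Why: Standard silylation of the secondary alcohol, needed so that the hydroxyl cannot be acylated when the acid chloride and ketene are generated; the ether should last until the final fluoride treatment.

Step 11
Reactants: 10 (3S)-3-(4-TIPSO-phenyl)pent-4-enoic acid; 15 (3R)-3-(TBSO)-1-(4-TIPSO-phenyl)hex-5-ene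
Product: 16 (3S,4E,7R)-7-(TBSO)-3,9-bis(4-TIPSO-phenyl)non-4-enoic acid
Conditions: 15 (3 equiv), second-generation Hoveyda–Grubbs catalyst (5 mol %), 1,4-benzoquinone (10 mol %), CH2Cl2, 40 °C
Reagents that add atoms: none
Why: Olefin cross-metathesis between the allylically branched terminal alkene of 10 and an excess of the unhindered homoallylic ether should give the thermodynamically favoured (E)-alkene; the catalyst tolerates the free acid and benzoquinone suppresses double-bond migration that would endanger C7.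

Step 12
Reactants: 17 3-phenylisoxazole
Product: 20 (triisopropylsilyloxy)acetylene, via 5-lithio-3-phenylisoxazole 18 (not isolated), via lithium ethynolate 19 (not isolated)
Conditions: n-BuLi (1.0 equiv), THF, −78 to −40 °C; TIPSOTf, −78 to 0 °C
Reagents that add atoms: triisopropylsilyl trifluoromethanesulfonate, CC(C)[Si](OS(=O)(=O)C(F)(F)F)(C(C)C)C(C)C
Why: Deprotonation at C5 of the isoxazole triggers ring fragmentation to benzonitrile and the lithium ynolate, and the bulky silyl triflate should silylate the ynolate at oxygen, as in the usual ynolate route to siloxyalkynes.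

Step 13
Reactants: 16 (3S,4E,7R)-7-(TBSO)-3,9-bis(4-TIPSO-phenyl)non-4-enoic acid; 20 (triisopropylsilyloxy)acetylene
Product: 23 4-[(1R,2E,5R)-5-(TBSO)-1,7-bis(4-TIPSO-phenyl)hept-2-en-1-yl]-3-(TIPSO)cyclobut-2-en-1-one (C4 epimers), via acid chloride 21 (not isolated), via aldoketene 22 (not isolated)
Conditions: 1-chloro-N,N,2-trimethylprop-1-en-1-amine, CH2Cl2, 0 °C to rt; then slow addition to 20 (3 equiv) and Et3N in CH2Cl2, 0 °C to rt
Reagents that add atoms: none
Why: Ketene–ynol ether [2+2] cycloaddition: the chloroenamine makes the acid chloride under neutral conditions, Et3N dehydrochlorinates it to the aldoketene, and the nucleophilic CH terminus of the siloxyalkyne attacks the ketene carbonyl carbon, so ring closure places the silyloxy group at C3 and the C7-bearing carbon at C4; the new ring stereocentre is inconsequential.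

Step 14
Reactants: 24 chloroacetaldehyde dimethyl acetal
Product: 27 methoxyacetylene, via 1-chloro-2-methoxyethene 25 (not isolated), via sodium methoxyacetylide 26 (not isolated)
Conditions: NaNH2 (3.3 equiv), liquid NH3, −33 °C; aq. NH4Cl, −70 °C; distillation into cold toluene
Reagents that add atoms: none
Why: Loss of methanol and then of HCl from the chloroacetal under NaNH2 (the classical alkoxyacetylene synthesis) gives the sodium acetylide, which is protonated on quenching and distilled as the volatile ynol ether.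

Step 15
Reactants: 23 4-[(1R,2E,5R)-5-(TBSO)-1,7-bis(4-TIPSO-phenyl)hept-2-en-1-yl]-3-(TIPSO)cyclobut-2-en-1-one; 27 methoxyacetylene
Product: 32 5-methoxy-2-[(1S,2E,5R)-5-(TBSO)-1,7-bis(4-TIPSO-phenyl)hept-2-en-1-yl]-3-(TIPSO)phenol, via vinylketene 28 (not isolated), via vinylcyclobutenone 29 (not isolated), via dienylketene 30 (not isolated), via cyclohexadienone 31 (not isolated)
Conditions: 27 (4 equiv), toluene, sealed tube, 80 °C then 110 °C
Reagents that add atoms: none
Why: Heating opens 23 by 4π-electrocyclic ring opening to the silyloxyvinylketene 28, whose carbonyl carbon is attacked by the nucleophilic CH terminus of methoxyacetylene in a regioselective [2+2] cycloaddition to give 29; reversible 4π opening of 29 feeds the cis-dienylketene 30, and ring A is closed by thermal disrotatory 6π-electrocyclisation (new C3'–C4' bond) to dienone 31, which tautomerises to the phenol. The reaction is a Danheiser benzannulation of a cyclobutenone with an alkoxyacetylene, applied here to a 3-silyloxy-4-alkylcyclobutenone, and is closely related to the siloxyalkyne–vinylketene route to resorcinol monosilyl ethers. No stereocentre is created: the sp3 ring carbons of 23, 29 and 31 are erased on aromatisation, and C7 and C3 are spectators. The step needs the regiochemistry of the [2+2] event, which the polarisation of the ynol ether secures and which places OMe para to C3', and outward rotation of the C7 substituent in the first ring opening, which is favoured for an alkyl group over hydrogen and keeps C7–H away from the ketene so that no 1,5-hydrogen shift can erase C7. Methoxyacetylene has no β-hydrogen and so cannot fragment to ketene at these temperatures, and its excess should outrun acylation of the product phenol by the vinylketene.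

Step 16
Reactants: 32 5-methoxy-2-[(1S,2E,5R)-5-(TBSO)-1,7-bis(4-TIPSO-phenyl)hept-2-en-1-yl]-3-(TIPSO)phenol
Product: 33 5-methoxy-2-[(1S,2E,5R)-5-(TBSO)-1,7-bis(4-TIPSO-phenyl)hept-2-en-1-yl]-1,3-bis(TIPSO)benzene
Conditions: TIPSOTf, 2,6-lutidine, CH2Cl2, 0 °C to rt
Reagents that add atoms: triisopropylsilyl trifluoromethanesulfonate, CC(C)[Si](OS(=O)(=O)C(F)(F)F)(C(C)C)C(C)C
Why: Silyl triflate/lutidine silylation of the hindered phenol; with both flanking oxygens now carrying TIPS, ring A has local twofold symmetry and its two remaining CH positions become equivalent.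

Step 17
Reactants: 33 5-methoxy-2-[(1S,2E,5R)-5-(TBSO)-1,7-bis(4-TIPSO-phenyl)hept-2-en-1-yl]-1,3-bis(TIPSO)benzene
Product: 34 4-bromo-5-methoxy-2-[(1S,2E,5R)-5-(TBSO)-1,7-bis(4-TIPSO-phenyl)hept-2-en-1-yl]-1,3-bis(TIPSO)benzene
Conditions: NBS (1.0 equiv), CH2Cl2, −78 to 0 °C
Reagents that add atoms: N-bromosuccinimide, O=C1CCC(=O)N1Br
Why: Electrophilic aromatic bromination: the triply oxygen-activated ring-A CH positions should react far faster than the alkene or the mono-oxygenated rings, their equivalence removes any regiochemical question, and no strong acid is formed that could ionise the C7–aryl bond.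

Step 18
Reactants: 34 4-bromo-5-methoxy-2-[(1S,2E,5R)-5-(TBSO)-1,7-bis(4-TIPSO-phenyl)hept-2-en-1-yl]-1,3-bis(TIPSO)benzene; 35 (E)-N-methoxy-N-methylcinnamamide
Product: 37 (E)-1-{6-methoxy-3-[(1S,2E,5R)-5-(TBSO)-1,7-bis(4-TIPSO-phenyl)hept-2-en-1-yl]-2,4-bis(TIPSO)phenyl}-3-phenylprop-2-en-1-one, via aryllithium 36 (not isolated)
Conditions: t-BuLi (2.05 equiv), THF, −78 °C; 35, −78 to −20 °C; aq. NH4Cl
Reagents that add atoms: none
Why: Bromine–lithium exchange followed by acylation of the aryllithium with the Weinreb amide, whose chelated tetrahedral adduct prevents over-addition and conjugate addition and releases the (E)-enone only on work-up; the acylated carbon becomes C1'.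

Step 19
Reactants: 37 (E)-1-{6-methoxy-3-[(1S,2E,5R)-5-(TBSO)-1,7-bis(4-TIPSO-phenyl)hept-2-en-1-yl]-2,4-bis(TIPSO)phenyl}-3-phenylprop-2-en-1-one
Product: 38 target
Conditions: Bu4NF, AcOH (1:1, excess), THF, 0 °C to rt
Reagents that add atoms: none
Why: Acetic acid-buffered fluoride should cleave the four aryl silyl ethers and the secondary TBS ether by fluoride-driven Si–O cleavage, avoiding both the basic conditions that could cyclise the 2'-hydroxychalcone to a flavanone and the acidic ones that could ionise C7.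

**Compound list**

1 | ethyl (E)-4-hydroxycinnamate | CCOC(=O)/C=C/c1ccc(O)cc1 | starting material
2 | ethyl (E)-3-[4-(tert-butyldimethylsilyloxy)phenyl]prop-2-enoate | CCOC(=O)/C=C/c1ccc(O[Si](C)(C)C(C)(C)C)cc1 | intermediate
3 | (E)-3-[4-(tert-butyldimethylsilyloxy)phenyl]prop-2-en-1-ol | OC/C=C/c1ccc(O[Si](C)(C)C(C)(C)C)cc1 | intermediate
4 | (E)-3-[4-(tert-butyldimethylsilyloxy)phenyl]prop-2-en-1-yl methyl carbonate | COC(=O)OC/C=C/c1ccc(O[Si](C)(C)C(C)(C)C)cc1 | intermediate
5 | dimethyl malonate | COC(=O)CC(=O)OC | starting material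
6 | dimethyl 2-{(1R)-1-[4-(tert-butyldimethylsilyloxy)phenyl]prop-2-en-1-yl}propanedioate | COC(=O)C(C(=O)OC)[C@@H](C=C)c1ccc(O[Si](C)(C)C(C)(C)C)cc1 | intermediate
7 | 2-[(1R)-1-(4-hydroxyphenyl)prop-2-en-1-yl]propanedioic acid | OC(=O)C(C(=O)O)[C@@H](C=C)c1ccc(O)cc1 | intermediate
8 | (3S)-3-(4-hydroxyphenyl)pent-4-enoic acid | OC(=O)C[C@@H](C=C)c1ccc(O)cc1 | intermediate
9 | triisopropylsilyl (3S)-3-[4-(triisopropylsilyloxy)phenyl]pent-4-enoate | CC(C)[Si](C(C)C)(C(C)C)OC(=O)C[C@@H](C=C)c1ccc(O[Si](C(C)C)(C(C)C)C(C)C)cc1 | intermediate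
10 | (3S)-3-[4-(triisopropylsilyloxy)phenyl]pent-4-enoic acid | OC(=O)C[C@@H](C=C)c1ccc(O[Si](C(C)C)(C(C)C)C(C)C)cc1 | intermediate
11 | methyl 3-(4-hydroxyphenyl)propanoate | COC(=O)CCc1ccc(O)cc1 | starting material
12 | methyl 3-[4-(triisopropylsilyloxy)phenyl]propanoate | COC(=O)CCc1ccc(O[Si](C(C)C)(C(C)C)C(C)C)cc1 | intermediate
13 | 3-[4-(triisopropylsilyloxy)phenyl]propanal | O=CCCc1ccc(O[Si](C(C)C)(C(C)C)C(C)C)cc1 | intermediate
14 | (3R)-1-[4-(triisopropylsilyloxy)phenyl]hex-5-en-3-ol | C=CC[C@H](O)CCc1ccc(O[Si](C(C)C)(C(C)C)C(C)C)cc1 | intermediate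
15 | (3R)-3-(tert-butyldimethylsilyloxy)-1-[4-(triisopropylsilyloxy)phenyl]hex-5-ene | C=CC[C@H](O[Si](C)(C)C(C)(C)C)CCc1ccc(O[Si](C(C)C)(C(C)C)C(C)C)cc1 | intermediate
16 | (3S,4E,7R)-7-(TBSO)-3,9-bis(4-TIPSO-phenyl)non-4-enoic acid | OC(=O)C[C@@H](/C=C/C[C@H](O[Si](C)(C)C(C)(C)C)CCc1ccc(O[Si](C(C)C)(C(C)C)C(C)C)cc1)c1ccc(O[Si](C(C)C)(C(C)C)C(C)C)cc1 | intermediate
17 | 3-phenylisoxazole | c1cc(-c2ccccc2)no1 | starting material
18 | 5-lithio-3-phenylisoxazole | [Li]c1cc(-c2ccccc2)no1 | intermediate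
19 | lithium ethynolate | [Li+].[O-]C#C | intermediate
20 | (triisopropylsilyloxy)acetylene | C#CO[Si](C(C)C)(C(C)C)C(C)C | intermediate
21 | (3S,4E,7R)-7-(TBSO)-3,9-bis(4-TIPSO-phenyl)non-4-enoyl chloride | ClC(=O)C[C@@H](/C=C/C[C@H](O[Si](C)(C)C(C)(C)C)CCc1ccc(O[Si](C(C)C)(C(C)C)C(C)C)cc1)c1ccc(O[Si](C(C)C)(C(C)C)C(C)C)cc1 | intermediate
22 | (3R,4E,7R)-7-(TBSO)-3,9-bis(4-TIPSO-phenyl)nona-1,4-dien-1-one (aldoketene) | O=C=C[C@@H](/C=C/C[C@H](O[Si](C)(C)C(C)(C)C)CCc1ccc(O[Si](C(C)C)(C(C)C)C(C)C)cc1)c1ccc(O[Si](C(C)C)(C(C)C)C(C)C)cc1 | intermediate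
23 | 4-[(1R,2E,5R)-5-(TBSO)-1,7-bis(4-TIPSO-phenyl)hept-2-en-1-yl]-3-(triisopropylsilyloxy)cyclobut-2-en-1-one (C4 epimers) | O=C1C=C(O[Si](C(C)C)(C(C)C)C(C)C)C1[C@@H](/C=C/C[C@H](O[Si](C)(C)C(C)(C)C)CCc1ccc(O[Si](C(C)C)(C(C)C)C(C)C)cc1)c1ccc(O[Si](C(C)C)(C(C)C)C(C)C)cc1 | intermediate
24 | chloroacetaldehyde dimethyl acetal | COC(CCl)OC | starting material
25 | 1-chloro-2-methoxyethene (E/Z) | COC=CCl | intermediate
26 | sodium methoxyacetylide | [Na+].[C-]#COC | intermediate
27 | methoxyacetylene | COC#C | intermediate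
28 | (3Z,5R,6E,9R)-9-(TBSO)-3-(TIPSO)-5,11-bis(4-TIPSO-phenyl)undeca-1,3,6-trien-1-one (vinylketene) | O=C=C/C(O[Si](C(C)C)(C(C)C)C(C)C)=C/[C@@H](/C=C/C[C@H](O[Si](C)(C)C(C)(C)C)CCc1ccc(O[Si](C(C)C)(C(C)C)C(C)C)cc1)c1ccc(O[Si](C(C)C)(C(C)C)C(C)C)cc1 | intermediate
29 | 3-methoxy-4-[(1Z,3R,4E,7R)-7-(TBSO)-1-(TIPSO)-3,9-bis(4-TIPSO-phenyl)nona-1,4-dien-1-yl]cyclobut-2-en-1-one (C4 epimers) | O=C1C=C(OC)C1/C(O[Si](C(C)C)(C(C)C)C(C)C)=C/[C@@H](/C=C/C[C@H](O[Si](C)(C)C(C)(C)C)CCc1ccc(O[Si](C(C)C)(C(C)C)C(C)C)cc1)c1ccc(O[Si](C(C)C)(C(C)C)C(C)C)cc1 | intermediate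
30 | (3E,5Z,7R,8E,11R)-3-methoxy-11-(TBSO)-5-(TIPSO)-7,13-bis(4-TIPSO-phenyl)trideca-1,3,5,8-tetraen-1-one (dienylketene) | O=C=C/C(OC)=C\C(O[Si](C(C)C)(C(C)C)C(C)C)=C\[C@@H](/C=C/C[C@H](O[Si](C)(C)C(C)(C)C)CCc1ccc(O[Si](C(C)C)(C(C)C)C(C)C)cc1)c1ccc(O[Si](C(C)C)(C(C)C)C(C)C)cc1 | intermediate
31 | 3-methoxy-6-[(1R,2E,5R)-5-(TBSO)-1,7-bis(4-TIPSO-phenyl)hept-2-en-1-yl]-5-(triisopropylsilyloxy)cyclohexa-2,4-dien-1-one (C6 epimers) | O=C1C=C(OC)C=C(O[Si](C(C)C)(C(C)C)C(C)C)C1[C@@H](/C=C/C[C@H](O[Si](C)(C)C(C)(C)C)CCc1ccc(O[Si](C(C)C)(C(C)C)C(C)C)cc1)c1ccc(O[Si](C(C)C)(C(C)C)C(C)C)cc1 | intermediate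
32 | 5-methoxy-2-[(1S,2E,5R)-5-(TBSO)-1,7-bis(4-TIPSO-phenyl)hept-2-en-1-yl]-3-(triisopropylsilyloxy)phenol | COc1cc(O)c([C@@H](/C=C/C[C@H](O[Si](C)(C)C(C)(C)C)CCc2ccc(O[Si](C(C)C)(C(C)C)C(C)C)cc2)c2ccc(O[Si](C(C)C)(C(C)C)C(C)C)cc2)c(O[Si](C(C)C)(C(C)C)C(C)C)c1 | intermediate
33 | 5-methoxy-2-[(1S,2E,5R)-5-(TBSO)-1,7-bis(4-TIPSO-phenyl)hept-2-en-1-yl]-1,3-bis(triisopropylsilyloxy)benzene | COc1cc(O[Si](C(C)C)(C(C)C)C(C)C)c([C@@H](/C=C/C[C@H](O[Si](C)(C)C(C)(C)C)CCc2ccc(O[Si](C(C)C)(C(C)C)C(C)C)cc2)c2ccc(O[Si](C(C)C)(C(C)C)C(C)C)cc2)c(O[Si](C(C)C)(C(C)C)C(C)C)c1 | intermediate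
34 | 4-bromo-5-methoxy-2-[(1S,2E,5R)-5-(TBSO)-1,7-bis(4-TIPSO-phenyl)hept-2-en-1-yl]-1,3-bis(triisopropylsilyloxy)benzene | COc1cc(O[Si](C(C)C)(C(C)C)C(C)C)c([C@@H](/C=C/C[C@H](O[Si](C)(C)C(C)(C)C)CCc2ccc(O[Si](C(C)C)(C(C)C)C(C)C)cc2)c2ccc(O[Si](C(C)C)(C(C)C)C(C)C)cc2)c(O[Si](C(C)C)(C(C)C)C(C)C)c1Br | intermediate
35 | (E)-N-methoxy-N-methylcinnamamide | CON(C)C(=O)/C=C/c1ccccc1 | starting material
36 | {6-methoxy-3-[(1S,2E,5R)-5-(TBSO)-1,7-bis(4-TIPSO-phenyl)hept-2-en-1-yl]-2,4-bis(triisopropylsilyloxy)phenyl}lithium | COc1cc(O[Si](C(C)C)(C(C)C)C(C)C)c([C@@H](/C=C/C[C@H](O[Si](C)(C)C(C)(C)C)CCc2ccc(O[Si](C(C)C)(C(C)C)C(C)C)cc2)c2ccc(O[Si](C(C)C)(C(C)C)C(C)C)cc2)c(O[Si](C(C)C)(C(C)C)C(C)C)c1[Li] | intermediate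
37 | (E)-1-{6-methoxy-3-[(1S,2E,5R)-5-(TBSO)-1,7-bis(4-TIPSO-phenyl)hept-2-en-1-yl]-2,4-bis(triisopropylsilyloxy)phenyl}-3-phenylprop-2-en-1-one | COc1cc(O[Si](C(C)C)(C(C)C)C(C)C)c([C@@H](/C=C/C[C@H](O[Si](C)(C)C(C)(C)C)CCc2ccc(O[Si](C(C)C)(C(C)C)C(C)C)cc2)c2ccc(O[Si](C(C)C)(C(C)C)C(C)C)cc2)c(O[Si](C(C)C)(C(C)C)C(C)C)c1C(=O)/C=C/c1ccccc1 | intermediate
38 | (E)-1-{2,4-dihydroxy-3-[(1S,2E,5R)-5-hydroxy-1,7-bis(4-hydroxyphenyl)hept-2-en-1-yl]-6-methoxyphenyl}-3-phenylprop-2-en-1-one | COc1cc(O)c([C@@H](/C=C/C[C@H](O)CCc2ccc(O)cc2)c2ccc(O)cc2)c(O)c1C(=O)/C=C/c1ccccc1 | target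

**Step count and risks**

Total steps: 19. Longest linear sequence: 13 steps (steps 1–6, 11, 13, 15–19).

Steps most likely to fail:

1. Step 15. The donor-stabilised cyclobutenone may open sluggishly. Inward rotation of the C7 substituent followed by a 1,5-hydrogen shift would destroy C7. The vinylogous silyl ester may lose its silyl group, or the product phenol may be acylated by the vinylketene. The fallback inverts the roles of the two partners, so that C7 rides on the siloxyalkyne and is never next to a ketene; it sets out from 16 and comes back at 32. Acid 16 is esterified with Me3SiCHN2 to the methyl (3S,4E,7R)-7-(TBSO)-3,9-bis(4-TIPSO-phenyl)non-4-enoate F1, which two rounds of LiN(SiMe3)2/CBr4 convert into the α,α-dibromo ester F2. Treatment of F2 with t-BuLi (4 equiv, THF, −78 to 0 °C) cleaves the ester dianion to the lithium ynolate, and TIPSOTf gives the siloxyalkyne F3. (E)-3-Methoxybut-2-enoyl chloride F4, made from the acid and (COCl)2, is dehydrochlorinated by Et3N at room temperature to 3-methoxybuta-1,3-dien-1-one F5. F5 is trapped by F3 in a [2+2] cycloaddition to the vinylcyclobutenone F6, and heating F6 in toluene at 110 °C (4π opening, 6π closure, tautomerisation) delivers 32.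

2. Step 12. The unhindered ynolate may be silylated at carbon, or the ynol silyl ether may undergo a 1,3-silyl shift, either of which would give the silylketene in place of 20. The fallback brings the silyl group in after the four-membered ring is made; it sets out from 16 and comes back at 23. tert-Butanol, KH and trichloroethylene give the (E)-1,2-dichlorovinyl tert-butyl ether F7, which n-BuLi (2.2 equiv, −78 °C) and a methanol quench convert into tert-butoxyacetylene F8. Used in the step 13 protocol with acid 16, F8 gives the 3-tert-butoxycyclobutenone F9. TIPSOTf/2,6-lutidine in CH2Cl2 then silylates the vinylogous ester carbonyl and expels isobutene, giving 23 with the C7-bearing carbon still sp3.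

3. Step 18. The ortho-silyloxy aryllithium may suffer an anionic 1,3-silyl migration from oxygen to carbon, and a doubly ortho-substituted aryllithium may add slowly to the amide. The fallback builds the acyl group on the free phenol without any organolithium on ring A; it sets out from 32 and comes back at 37. Ortho-formylation of 32 with MgCl2, Et3N and paraformaldehyde in MeCN at 80 °C (only one ortho position is free) gives the salicylaldehyde F10. TIPSOTf/2,6-lutidine then gives the bis-silyl aldehyde F11, and (E)-PhCH=CHMgBr in THF at −78 °C gives the allylic alcohol F12. MnO2 in CH2Cl2 oxidises F12 to 37.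

**Further compounds**

F1 | step 15 | methyl (3S,4E,7R)-7-(TBSO)-3,9-bis(4-TIPSO-phenyl)non-4-enoate | COC(=O)C[C@@H](/C=C/C[C@H](O[Si](C)(C)C(C)(C)C)CCc1ccc(O[Si](C(C)C)(C(C)C)C(C)C)cc1)c1ccc(O[Si](C(C)C)(C(C)C)C(C)C)cc1
F2 | step 15 | methyl (3S,4E,7R)-2,2-dibromo-7-(TBSO)-3,9-bis(4-TIPSO-phenyl)non-4-enoate | COC(=O)C(Br)(Br)[C@@H](/C=C/C[C@H](O[Si](C)(C)C(C)(C)C)CCc1ccc(O[Si](C(C)C)(C(C)C)C(C)C)cc1)c1ccc(O[Si](C(C)C)(C(C)C)C(C)C)cc1
F3 | step 15 | triisopropyl{[(3S,4E,7R)-7-(TBSO)-3,9-bis(4-TIPSO-phenyl)non-4-en-1-yn-1-yl]oxy}silane | CC(C)[Si](C(C)C)(C(C)C)OC#C[C@@H](/C=C/C[C@H](O[Si](C)(C)C(C)(C)C)CCc1ccc(O[Si](C(C)C)(C(C)C)C(C)C)cc1)c1ccc(O[Si](C(C)C)(C(C)C)C(C)C)cc1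
F4 | step 15 | (E)-3-methoxybut-2-enoyl chloride | CO/C(C)=C/C(Cl)=O
F5 | step 15 | 3-methoxybuta-1,3-dien-1-one | C=C(OC)C=C=O
F6 | step 15 | 4-(1-methoxyethenyl)-2-[(1S,2E,5R)-5-(TBSO)-1,7-bis(4-TIPSO-phenyl)hept-2-en-1-yl]-3-(triisopropylsilyloxy)cyclobut-2-en-1-one (C4 epimers) | C=C(OC)C1C(=O)C([C@@H](/C=C/C[C@H](O[Si](C)(C)C(C)(C)C)CCc2ccc(O[Si](C(C)C)(C(C)C)C(C)C)cc2)c2ccc(O[Si](C(C)C)(C(C)C)C(C)C)cc2)=C1O[Si](C(C)C)(C(C)C)C(C)C
F7 | step 12 | (E)-1-tert-butoxy-1,2-dichloroethene | CC(C)(C)O/C(Cl)=C\Cl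
F8 | step 12 | tert-butoxyacetylene | CC(C)(C)OC#C
F9 | step 12 | 3-tert-butoxy-4-[(1R,2E,5R)-5-(TBSO)-1,7-bis(4-TIPSO-phenyl)hept-2-en-1-yl]cyclobut-2-en-1-one (C4 epimers) | O=C1C=C(OC(C)(C)C)C1[C@@H](/C=C/C[C@H](O[Si](C)(C)C(C)(C)C)CCc1ccc(O[Si](C(C)C)(C(C)C)C(C)C)cc1)c1ccc(O[Si](C(C)C)(C(C)C)C(C)C)cc1
F10 | step 18 | 2-hydroxy-6-methoxy-3-[(1S,2E,5R)-5-(TBSO)-1,7-bis(4-TIPSO-phenyl)hept-2-en-1-yl]-4-(triisopropylsilyloxy)benzaldehyde | COc1c(C=O)c(O)c([C@@H](/C=C/C[C@H](O[Si](C)(C)C(C)(C)C)CCc2ccc(O[Si](C(C)C)(C(C)C)C(C)C)cc2)c2ccc(O[Si](C(C)C)(C(C)C)C(C)C)cc2)c(O[Si](C(C)C)(C(C)C)C(C)C)c1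
F11 | step 18 | 6-methoxy-3-[(1S,2E,5R)-5-(TBSO)-1,7-bis(4-TIPSO-phenyl)hept-2-en-1-yl]-2,4-bis(triisopropylsilyloxy)benzaldehyde | COc1c(C=O)c(O[Si](C(C)C)(C(C)C)C(C)C)c([C@@H](/C=C/C[C@H](O[Si](C)(C)C(C)(C)C)CCc2ccc(O[Si](C(C)C)(C(C)C)C(C)C)cc2)c2ccc(O[Si](C(C)C)(C(C)C)C(C)C)cc2)c(O[Si](C(C)C)(C(C)C)C(C)C)c1
F12 | step 18 | (E)-1-{6-methoxy-3-[(1S,2E,5R)-5-(TBSO)-1,7-bis(4-TIPSO-phenyl)hept-2-en-1-yl]-2,4-bis(triisopropylsilyloxy)phenyl}-3-phenylprop-2-en-1-ol (carbinol epimers) | COc1c(C(O)/C=C/c2ccccc2)c(O[Si](C(C)C)(C(C)C)C(C)C)c([C@@H](/C=C/C[C@H](O[Si](C)(C)C(C)(C)C)CCc2ccc(O[Si](C(C)C)(C(C)C)C(C)C)cc2)c2ccc(O[Si](C(C)C)(C(C)C)C(C)C)cc2)c(O[Si](C(C)C)(C(C)C)C(C)C)c1
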